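## Retrosynthetic overview

1. Target ⇒ the C8 ester bond is made last, by site-selective angeloylation of an 8,10,11-triol; the anti-8,10-diol ⇒ hydroxyl-directed reduction of a β-hydroxy ketone.
2. C8–C9 bond ⇒ amine-catalysed aldol between a ring-bound 2-substituted acrolein and 3-hydroxy-3-methylbutan-2-one; the acrolein ⇒ allylic oxidation of an isopropenyl group.
3. Oxirane ring (formed second) ⇒ hydroxyl-directed epoxidation of a cis allylic alcohol made from a carvone-type enone; enone ⇒ singlet-oxygen ene reaction and dehydration of an allylic angelate.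
4. Ring angelate (C6–O, cis to the side chain) ⇒ Mitsunobu inversion of trans-isopiperitenol by angelic acid.
5. Cyclohexene ring (formed first, with the first stereocentres) ⇒ Brønsted-acid-organocatalysed asymmetric carbonyl–ene cyclization of achiral neral.

Assumption: neral (geometrically pure (2Z)-citral) is taken as a purchasable achiral starting material.

Locants: target numbering is used throughout: ring C1 (C=O), C2 (C–CH3), C3, C4, C5 (bears the side chain), C6 (ring ester carbon); side chain C7 (=CH2 carbon), C8, C9, C10, C11.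

## Route

Step 1
Reactants: 1 neral [(2Z)-3,7-dimethylocta-2,6-dienal]
Product: 2 (1S,6R)-3-methyl-6-(prop-1-en-2-yl)cyclohex-2-en-1-ol (trans-isopiperitenol)
Conditions: confined chiral imidodiphosphorimidate (IDPi) Brønsted acid, antipode that gives the (1S,6R) alcohol (1 mol %), CHCl3, −40 °C
Reagents that add atoms: none
Why: Asymmetric intramolecular carbonyl–ene (type-one, Prins-type) cyclization, known for neral under confined IDPi catalysis: the activated aldehyde held in the chiral anion pocket is attacked by the C5=C7 alkene through a chair transition state with the carbonyl oxygen equatorial and hydrogen transfer from the (E)-methyl, which gives the trans ring, and the chosen catalyst antipode fixes C5 as R together with the C6 carbinol (inverted in step 2).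

Step 2
Reactants: 2 trans-isopiperitenol; 3 angelic acid [(2Z)-2-methylbut-2-enoic acid]
Product: 4 (1R,6R)-3-methyl-6-(prop-1-en-2-yl)cyclohex-2-en-1-yl (2Z)-2-methylbut-2-enoate (cis-isopiperitenyl angelate)
Conditions: 3 (1.3 equiv), PPh3, DIAD, toluene, −20 → 0 °C
Reagents that add atoms: angelic acid 3, C/C=C(/C)C(=O)O
Why: Mitsunobu esterification: SN2 attack of angelate on the allylic alkoxyphosphonium inverts C6 and turns the trans alcohol into the cis ester, O-alkylation of the carboxylate cannot isomerise the (Z)-alkene, and the low temperature suppresses ionisation to the allyl cation.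

Step 3
Reactants: 4 cis-isopiperitenyl angelate
Product: 7 (1S,6R)-3-methyl-2-oxo-6-(prop-1-en-2-yl)cyclohex-3-en-1-yl (2Z)-2-methylbut-2-enoate, via allylic hydroperoxide 5 (not isolated), via allylic peracetate 6 (not isolated)
Conditions: O2, tetraphenylporphyrin (0.5 mol %), white LED, Ac2O, pyridine, CH2Cl2, 0 → 20 °C
Reagents that add atoms: dioxygen, O=O
Why: Schenck ene reaction followed by Kornblum–DeLaMare-type elimination in one pot: singlet oxygen adds at C1 on the more substituted side of the ring alkene with abstraction of a C3 hydrogen (the hydrogen geminal to the ester is not abstracted, and the 1,1-disubstituted and ester alkenes react far more slowly), and pyridine-induced loss of acetic acid from the peracetate gives the 2-methyl enone without touching C5 or C6.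

Step 4
Reactants: 7 cis-6-angeloyloxy enone
Product: 8 (1S,2R,6R)-2-hydroxy-3-methyl-6-(prop-1-en-2-yl)cyclohex-3-en-1-yl (2Z)-2-methylbut-2-enoate
Conditions: NaBH4, CeCl3·7H2O, MeOH, −78 °C; AcOH quench
Reagents that add atoms: none
Why: Luche 1,2-reduction: hydride adds to C1 axially on the face away from the pseudoaxial C6 ester, so the temporary C1 carbinol is cis to the ester and the isopropenyl group (as in the reduction of carvone to cis-carveol), and the cold, near-neutral medium limits acyl migration.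

Step 5
Reactants: 8 all-cis allylic alcohol
Product: 10 (1R,3S,4R,6R)-1-methyl-2-oxo-4-(prop-1-en-2-yl)-7-oxabicyclo[4.1.0]heptan-3-yl (2Z)-2-methylbut-2-enoate, via epoxy alcohol 9 (not isolated)
Conditions: VO(acac)2 (2 mol %), t-BuOOH (1.2 equiv), CH2Cl2, 0 °C; then Dess–Martin periodinane, rt
Reagents that add atoms: tert-butyl hydroperoxide, CC(C)(C)OO
Why: VO(acac)2-catalysed hydroxyl-directed epoxidation (Sharpless–Michaelson) delivers oxygen to C2=C3 on the face of the C1 hydroxyl, which sets C2 and C3 cis to the ester and the side chain and leaves the isopropenyl and angelate alkenes alone, and Dess–Martin oxidation then returns C1 to the ketone.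

Step 6
Reactants: 10 all-cis epoxy ketone
Product: 12 (1R,3S,4R,6R)-1-methyl-2-oxo-4-(3-oxoprop-1-en-2-yl)-7-oxabicyclo[4.1.0]heptan-3-yl (2Z)-2-methylbut-2-enoate, via primary allylic alcohol 11 (not isolated)
Conditions: SeO2 (0.5 equiv), t-BuOOH (3 equiv), salicylic acid (0.1 equiv), CH2Cl2, rt; then activated MnO2, rt
Reagents that add atoms: selenium dioxide, O=[Se]=O; tert-butyl hydroperoxide, CC(C)(C)OO
Why: SeO2 allylic oxidation (ene then [2,3]-sigmatropic shift, catalytic Sharpless variant) oxidises the methyl of the only electron-rich alkene left, and MnO2 takes the primary allylic alcohol on to the 2-substituted acrolein; no stereocentre is touched.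

Step 7
Reactants: 12 ring-bound 2-substituted acrolein; 13 3-hydroxy-3-methylbutan-2-one
Product: 14 (1R,3S,4R,6R)-4-[(3S)-3,6-dihydroxy-6-methyl-5-oxohept-1-en-2-yl]-1-methyl-2-oxo-7-oxabicyclo[4.1.0]heptan-3-yl (2Z)-2-methylbut-2-enoate
Conditions: D-proline (30 mol %), 13 (10 equiv), DMSO, 4 °C
Reagents that add atoms: 3-hydroxy-3-methylbutan-2-one 13, CC(=O)C(C)(C)O
Why: Proposed new method: enamine aldol addition onto an α-methylene aldehyde (2-substituted acrolein) acceptor with a tertiary α-hydroxy methyl ketone donor, a pairing not yet shown in enamine catalysis; D-proline forms the enamine of 13 only on the methyl side (the other α-carbon is quaternary), its carboxylic acid hydrogen-bonds the formyl oxygen in a Houk–List chair so that the enamine adds 1,2 to the si face and sets C8 as S under catalyst control, the α-substituent disfavours iminium formation and conjugate addition at the acceptor, and aza-Michael adducts of the catalyst revert; the closest known reaction is the proline-catalysed List–Barbas aldol of acetone or hydroxyacetone with α-branched aldehydes.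

Step 8
Reactants: 14 β-hydroxy ketone
Product: 15 (1R,3S,4R,6R)-1-methyl-2-oxo-4-[(3S,5S)-3,5,6-trihydroxy-6-methylhept-1-en-2-yl]-7-oxabicyclo[4.1.0]heptan-3-yl (2Z)-2-methylbut-2-enoate
Conditions: Me4NBH(OAc)3 (5 equiv), MeCN/AcOH 1:1, −30 °C
Reagents that add atoms: none
Why: Evans–Saksena reduction: the C8 hydroxyl exchanges onto boron and delivers hydride to the C10 ketone through a chair transition state, giving the 1,3-anti diol (C10 S), while the ring ketone has no free hydroxyl nearby and is not reduced by the triacetoxyborohydride.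

Step 9
Reactants: 15 8,10,11-triol; 3 angelic acid
Product: 16 (1R,3S,4R,6R)-4-[(3S,5S)-5,6-dihydroxy-6-methyl-3-{[(2Z)-2-methylbut-2-enoyl]oxy}hept-1-en-2-yl]-1-methyl-2-oxo-7-oxabicyclo[4.1.0]heptan-3-yl (2Z)-2-methylbut-2-enoate (CNP0127352.2)
Conditions: 3, 2,4,6-trichlorobenzoyl chloride, Et3N, toluene, rt (mixed anhydride, 1.3 equiv); then 15, toluene, 70 °C
Reagents that add atoms: angelic acid 3, C/C=C(/C)C(=O)O
Why: Yamaguchi-type esterification with the preformed mixed anhydride and no DMAP, so the (Z)-alkene is kept; the secondary allylic C8 hydroxyl reacts in preference to the neopentyl-like C10 hydroxyl and the tertiary C11 hydroxyl, and no stereocentre changes.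

## Compound list

1 | neral, (2Z)-3,7-dimethylocta-2,6-dienal | CC(C)=CCC/C(C)=C\C=O | starting material
2 | (1S,6R)-3-methyl-6-(prop-1-en-2-yl)cyclohex-2-en-1-ol (trans-isopiperitenol) | C=C(C)[C@H]1CCC(C)=C[C@@H]1O | intermediate
3 | angelic acid, (2Z)-2-methylbut-2-enoic acid | C/C=C(/C)C(=O)O | starting material
4 | (1R,6R)-3-methyl-6-(prop-1-en-2-yl)cyclohex-2-en-1-yl (2Z)-2-methylbut-2-enoate | C=C(C)[C@H]1CCC(C)=C[C@H]1OC(=O)/C(C)=C\C | intermediate
5 | (1S,2S,6R)-2-hydroperoxy-3-methyl-6-(prop-1-en-2-yl)cyclohex-3-en-1-yl (2Z)-2-methylbut-2-enoate (hydroperoxide trans to the ester) | C=C(C)[C@H]1CC=C(C)[C@H](OO)[C@H]1OC(=O)/C(C)=C\C | intermediate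
6 | (1S,2S,6R)-2-(acetylperoxy)-3-methyl-6-(prop-1-en-2-yl)cyclohex-3-en-1-yl (2Z)-2-methylbut-2-enoate | C=C(C)[C@H]1CC=C(C)[C@H](OOC(C)=O)[C@H]1OC(=O)/C(C)=C\C | intermediate
7 | (1S,6R)-3-methyl-2-oxo-6-(prop-1-en-2-yl)cyclohex-3-en-1-yl (2Z)-2-methylbut-2-enoate | C=C(C)[C@H]1CC=C(C)C(=O)[C@H]1OC(=O)/C(C)=C\C | intermediate
8 | (1S,2R,6R)-2-hydroxy-3-methyl-6-(prop-1-en-2-yl)cyclohex-3-en-1-yl (2Z)-2-methylbut-2-enoate (OH, ester and isopropenyl all cis) | C=C(C)[C@H]1CC=C(C)[C@@H](O)[C@H]1OC(=O)/C(C)=C\C | intermediate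
9 | (1S,2S,3S,4R,6R)-2-hydroxy-1-methyl-4-(prop-1-en-2-yl)-7-oxabicyclo[4.1.0]heptan-3-yl (2Z)-2-methylbut-2-enoate | C=C(C)[C@H]1C[C@H]2O[C@@]2(C)[C@@H](O)[C@H]1OC(=O)/C(C)=C\C | intermediate
10 | (1R,3S,4R,6R)-1-methyl-2-oxo-4-(prop-1-en-2-yl)-7-oxabicyclo[4.1.0]heptan-3-yl (2Z)-2-methylbut-2-enoate | C=C(C)[C@H]1C[C@H]2O[C@@]2(C)C(=O)[C@H]1OC(=O)/C(C)=C\C | intermediate
11 | (1R,3S,4R,6R)-4-(3-hydroxyprop-1-en-2-yl)-1-methyl-2-oxo-7-oxabicyclo[4.1.0]heptan-3-yl (2Z)-2-methylbut-2-enoate | C=C(CO)[C@H]1C[C@H]2O[C@@]2(C)C(=O)[C@H]1OC(=O)/C(C)=C\C | intermediate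
12 | (1R,3S,4R,6R)-1-methyl-2-oxo-4-(3-oxoprop-1-en-2-yl)-7-oxabicyclo[4.1.0]heptan-3-yl (2Z)-2-methylbut-2-enoate | C=C(C=O)[C@H]1C[C@H]2O[C@@]2(C)C(=O)[C@H]1OC(=O)/C(C)=C\C | intermediate
13 | 3-hydroxy-3-methylbutan-2-one | CC(=O)C(C)(C)O | starting material
14 | (1R,3S,4R,6R)-4-[(3S)-3,6-dihydroxy-6-methyl-5-oxohept-1-en-2-yl]-1-methyl-2-oxo-7-oxabicyclo[4.1.0]heptan-3-yl (2Z)-2-methylbut-2-enoate | C=C([C@H](CC(=O)C(C)(C)O)O)[C@H]1C[C@H]2O[C@@]2(C)C(=O)[C@H]1OC(=O)/C(C)=C\C | intermediate
15 | (1R,3S,4R,6R)-1-methyl-2-oxo-4-[(3S,5S)-3,5,6-trihydroxy-6-methylhept-1-en-2-yl]-7-oxabicyclo[4.1.0]heptan-3-yl (2Z)-2-methylbut-2-enoate | C=C([C@H](C[C@H](O)C(C)(C)O)O)[C@H]1C[C@H]2O[C@@]2(C)C(=O)[C@H]1OC(=O)/C(C)=C\C | intermediate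
16 | (1R,3S,4R,6R)-4-[(3S,5S)-5,6-dihydroxy-6-methyl-3-{[(2Z)-2-methylbut-2-enoyl]oxy}hept-1-en-2-yl]-1-methyl-2-oxo-7-oxabicyclo[4.1.0]heptan-3-yl (2Z)-2-methylbut-2-enoate | C=C([C@H](C[C@H](O)C(C)(C)O)OC(=O)/C(C)=C\C)[C@H]1C[C@H]2O[C@@]2(C)C(=O)[C@H]1OC(=O)/C(C)=C\C | target

## Step count and risks

Total step count: 9. Longest linear sequence: 9 (neral to target).

Three steps most likely to fail:

Step 6 (allylic oxidation of the isopropenyl group). SeO2 can also abstract the C5 methine hydrogen to give a tertiary allylic alcohol, and yields on isopropenyl groups are often modest; the epoxy ketone and the cis α-acyloxy ketone limit how hard the reaction can be pushed. The fallback sets out from 10. Ene-type allylic chlorination with NaOCl and CeCl3·7H2O in CH2Cl2/H2O at 0 °C, which is well behaved on the isopropenyl group of carvone-type ketones, gives the allylic chloride F1. Ganem oxidation of this chloride with trimethylamine N-oxide in DMSO at rt gives the aldehyde, and the route is rejoined at 12.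

Step 7 (the proposed new aldol). The enamine may add to the unhindered methylene terminus of 12 instead of the formyl group, the catalyst may be held up as its aza-Michael adduct, the aldol may dehydrate, and the amine could epimerise C6. The fallback uses known chemistry and sets out from 12. Ketone 13 is silylated with Et3SiCl and imidazole to the silyl ether F2. Its diisopinocampheylboron enolate, made with Ipc2BCl and Et3N in Et2O at −78 °C, adds 1,2 to 12 under reagent control (Paterson aldol, with the borane as a single enantiomer chosen for si-face attack). A non-oxidative work-up gives the silyl-protected aldol F3, and HF·pyridine in THF removes the silyl group, rejoining the route at 14.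

Step 9 (site-selective angeloylation). The C10 hydroxyl may compete with C8, and prolonged heating risks partial Z to E isomerisation or C6 epimerisation. The fallback sets out from 15. 2,2-Dimethoxypropane and PPTS close the 10,11-acetonide F4; the five-membered dioxolane is preferred over the twist-boat dioxane that an anti-1,3-diol would need. The only free hydroxyl (C8) is then angeloylated with the same mixed anhydride to give the acetonide 8-angelate F5. Aqueous AcOH (80%) at rt removes the acetonide, and the route is rejoined at 16.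

## Further compounds

F1 | step 6 | (1R,3S,4R,6R)-4-(3-chloroprop-1-en-2-yl)-1-methyl-2-oxo-7-oxabicyclo[4.1.0]heptan-3-yl (2Z)-2-methylbut-2-enoate | C=C(CCl)[C@H]1C[C@H]2O[C@@]2(C)C(=O)[C@H]1OC(=O)/C(C)=C\C
F2 | step 7 | 3-methyl-3-[(triethylsilyl)oxy]butan-2-one | CC(=O)C(C)(C)O[Si](CC)(CC)CC
F3 | step 7 | (1R,3S,4R,6R)-4-{(3S)-3-hydroxy-6-methyl-5-oxo-6-[(triethylsilyl)oxy]hept-1-en-2-yl}-1-methyl-2-oxo-7-oxabicyclo[4.1.0]heptan-3-yl (2Z)-2-methylbut-2-enoate | C=C([C@H](CC(=O)C(C)(C)O[Si](CC)(CC)CC)O)[C@H]1C[C@H]2O[C@@]2(C)C(=O)[C@H]1OC(=O)/C(C)=C\C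
F4 | step 9 | (1R,3S,4R,6R)-4-{(3S)-3-hydroxy-4-[(4S)-2,2,5,5-tetramethyl-1,3-dioxolan-4-yl]but-1-en-2-yl}-1-methyl-2-oxo-7-oxabicyclo[4.1.0]heptan-3-yl (2Z)-2-methylbut-2-enoate | C=C([C@H](C[C@@H]3OC(C)(C)OC3(C)C)O)[C@H]1C[C@H]2O[C@@]2(C)C(=O)[C@H]1OC(=O)/C(C)=C\C
F5 | step 9 | (1R,3S,4R,6R)-1-methyl-4-{(3S)-3-{[(2Z)-2-methylbut-2-enoyl]oxy}-4-[(4S)-2,2,5,5-tetramethyl-1,3-dioxolan-4-yl]but-1-en-2-yl}-2-oxo-7-oxabicyclo[4.1.0]heptan-3-yl (2Z)-2-methylbut-2-enoate | C=C([C@H](C[C@@H]3OC(C)(C)OC3(C)C)OC(=O)/C(C)=C\C)[C@H]1C[C@H]2O[C@@]2(C)C(=O)[C@H]1OC(=O)/C(C)=C\C
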